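**Early readings.** At early times the cedar flask gave me two curves that did not match: by 12.0 min the starting material had lost 15 percentage points, but target stood at 10.6%, a share of 73.1%. So 3.9 points had gone elsewhere. That gap is a rough reading, the difference of readings that each scatter by 0.5 points.

| setting | cedar | Monday's | Wednesday's | Saturday's |
|---|---|---|---|---|
| starting material | 0.050 M | 0.050 M | 0.050 M | 0.050 M |
| first nucleophile | 0.045 M | 0.0300 M | 0.0300 M | 0.0300 M |
| second nucleophile | 0.040 M | 0.0400 M | 0.0400 M | 0.0400 M |
| temperature | 45 °C | 45 °C | 25 °C | 5 °C |
| remark | run made earlier |  |  |  |
| time |  | 2.0 h | 2.0 h | 2.0 h |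

cedar run (percent of the starting material charged)

| time / min | target / % | starting material / % |
|---|---|---|
| 1.00 | 1.1 | 97.4 |
| 2.00 | 2.3 | 96.5 |
| 5.00 | 6.4 | 92.0 |
| 12.0 | 10.6 | 85.5 |

(scatter of a reading: 0.5 percentage points)

- the earlier runs do not show what temperature does; that part of a forecast is a guess

1. the flask that comes out highest in amount of target, in percent of the starting material charged, or "all alike" when all lie within 1.5 percentage points (Monday's / Wednesday's / Saturday's / all alike)
2. target at the end, in percent of the starting material charged, Monday's
3. target at the end, in percent of the starting material charged, Wednesday's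
4. target at the end, in percent of the starting material charged, Saturday's

**Capture factor.** I assumed that second nucleophile took up the gap. The capture factor (selectivity factor), target over gap with each divided by the charged concentration of its nucleophile, then came to 2.42.

**For the bench.** Monday's, Wednesday's and Saturday's held [first nucleophile] = 0.0300 M against [second nucleophile] = 0.0400 M. With that factor I expected target to be 64.4% of whatever starting material had lost by the time you came. I carried this across temperature as a guess. In my reckoning, the lower [first nucleophile] took the share below cedar's.

**The forecast.** The forecast named Monday's highest, with 34%, 15% and 3.5% of target for Monday's, Wednesday's and Saturday's. It held that “about 75% of what is consumed becomes target”, and my share stood lower than that.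

**The flasks.** Monday's gave 22.0%, Wednesday's 12.8% and Saturday's 3.62%, so Monday's stood highest, 12 points below the forecast's figure for it. Monday's had converted 38.9% of its starting material by 2.0 h. My share turned that into 25.1% of target, still 3.1 points above the flask.

    second nucleophile → decomposed reagent (k = 0.00120 /min, Ea = 94.0 kJ/mol)
    first nucleophile ⇌ dormant form (K = 2.50, k = 0.0130 /min, Ea = 84.0 kJ/mol, ΔH = 12.0 kJ/mol)
    first nucleophile + intermediate → target (k = 11.0 /M/min, Ea = 49.0 kJ/mol)
    starting material ⇌ intermediate (K = 0.00860, k = 0.0160 /min, Ea = 88.0 kJ/mol, ΔH = 8.00 kJ/mol)
    second nucleophile + intermediate → other capture product (k = 2.80 /M/min, Ea = 50.0 kJ/mol)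
    (constants at 25 °C)

**Second flask.** A neighbour, Wednesday's with [starting material] = 0.20 M, kept both nucleophile charges, so the capture factor of 2.42 again gave a share of 64.4%. Computed, it ended with 83.6% of its starting material and 8.74% of target, a share of 53.3%, lower than that.

(The numbers in the tables are simulated on assumed constants; scatter was added.)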